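Ring C is opened at C3–C4. Because the C4 ketone carbon sits on ring A next to the carbon that carries O1, ring C can be read as a ring-A formyl C–H bond added across a 1-arylvinyl group held on O1; the substituted alkene carbon becomes C2. One rhodium-catalysed, ligand-controlled hydroacylation therefore forms C3–C4, closes ring C and sets (S)-C2. Its substrate is a fully substituted benzaldehyde bearing the O-(1-arylvinyl) ether on one ortho oxygen and a TBS ether on the other (future O5), with the B-ring phenol also as a TBS ether; it is made from an aryl vanillate by titanium methylenation, and both silyl groups fall in the last step.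

Key step: step 7

Assumption: the hand of the bisphosphine that gives 2S cannot be predicted with confidence; the first run settles the choice.

Remarks on the design:
- The oxygen that ends as the C5 hydroxyl stays silylated through step 7. As a rhodium-bound phenoxide it would hold the metal on the flank of the acyl group away from the O1 vinyl ether, since the metal cannot be syn to both ortho oxygens. A free acidic phenol beside a cationic catalyst could also release acid onto the enol ether.
- The aldehyde is masked only after the mono-aroylation, because that selectivity depends on the formyl chelate. No free hydroxyl is present in the titanium step.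
- An aldehyde ortho to an O-vinyl ether is a latent flavylium under acid. From step 6 on the only acidic operation is a brief, water-rich, weakly acidic acetal release.

Step 1
Reactants: 1 2,4,6-trihydroxybenzaldehyde; 2 prenyl bromide (2 equiv)
Product: 3 2,4,6-trihydroxy-3,5-bis(3-methylbut-2-enyl)benzaldehyde
Conditions: KOH (aq., 10%), 0 °C → rt
Reagents that add atoms: none
Why: In water the hydrogen-bonded phloroglucinol phenolate reacts through carbon, and C3 and C5 are the only free ring positions, so two C-alkylations (phenolate C-prenylation) should give the 3,5-diprenyl aldehyde.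

Step 2
Reactants: 3 2,4,6-trihydroxy-3,5-bis(3-methylbut-2-enyl)benzaldehyde
Product: 4 2,6-dihydroxy-4-methoxy-3,5-bis(3-methylbut-2-enyl)benzaldehyde
Conditions: Me2SO4 (1.0 equiv), K2CO3 (1.0 equiv), acetone, rt
Reagents that add atoms: dimethyl sulfate, COS(=O)(=O)OC
Why: The 4-hydroxyl, para to the formyl group and outside its chelate, is the most acidic, so one equivalent of weak base and dimethyl sulfate should methylate it selectively (Williamson ether synthesis) while the two ortho hydroxyls remain.

Step 3
Reactants: 5 vanillic acid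
Product: 7 4-(tert-butyldimethylsilyloxy)-3-methoxybenzoic acid, via silyl ester 6 (not isolated)
Conditions: TBSCl (2.2 equiv), imidazole, DMF, rt; then AcOH–THF–H2O, rt
Reagents that add atoms: tert-butyldimethylsilyl chloride, CC(C)(C)[Si](C)(C)Cl
Why: Silyl chloride and imidazole silylate both the phenol and the acid, and the silyl ester is far more labile to water than the aryl silyl ether, so dilute aqueous acetic acid should return the acid with the phenol still protected (silylation, selective silyl ester hydrolysis).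

Step 4
Reactants: 7 4-(tert-butyldimethylsilyloxy)-3-methoxybenzoic acid; 4 2,6-dihydroxy-4-methoxy-3,5-bis(3-methylbut-2-enyl)benzaldehyde
Product: 9 2-formyl-3-hydroxy-5-methoxy-4,6-bis(3-methylbut-2-enyl)phenyl 4-(tert-butyldimethylsilyloxy)-3-methoxybenzoate, via acid chloride 8 (not isolated)
Conditions: (COCl)2, DMF (cat.), CH2Cl2, 0 °C → rt, evaporate; then 4 (1.1 equiv), Et3N, DMAP (cat.), CH2Cl2, −20 → 0 °C
Reagents that add atoms: none
Why: Acid chloride formation and O-acylation of a phenol; the two phenols of 4 are equivalent, and after the first acylation the remaining hydroxyl is locked in the formyl chelate and flanked by a prenyl group, so the mono-ester should dominate.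

Step 5
Reactants: 9 2-formyl-3-hydroxy-5-methoxy-4,6-bis(3-methylbut-2-enyl)phenyl 4-(tert-butyldimethylsilyloxy)-3-methoxybenzoate
Product: 11 3-(tert-butyldimethylsilyloxy)-2-(dimethoxymethyl)-5-methoxy-4,6-bis(3-methylbut-2-enyl)phenyl 4-(tert-butyldimethylsilyloxy)-3-methoxybenzoate, via silyl ether aldehyde 10 (not isolated)
Conditions: TBSOTf, 2,6-lutidine, CH2Cl2, 0 °C; then MeOTMS, TMSOTf (cat., in excess over residual lutidine), −78 → −30 °C; Et3N quench
Reagents that add atoms: tert-butyldimethylsilyl triflate, CC(C)(C)[Si](C)(C)OS(=O)(=O)C(F)(F)F; methoxytrimethylsilane, CO[Si](C)(C)C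
Why: The silyl triflate silylates the chelated phenol, and silyl-triflate-catalysed acetalisation with an alkoxysilane is driven by hexamethyldisiloxane formation and is aprotic and non-nucleophilic, so the hindered aldehyde should be masked without loss of the activated aryl ester, the TBS ethers or the prenyl groups.

Step 6
Reactants: 11 3-(tert-butyldimethylsilyloxy)-2-(dimethoxymethyl)-5-methoxy-4,6-bis(3-methylbut-2-enyl)phenyl 4-(tert-butyldimethylsilyloxy)-3-methoxybenzoate
Product: 13 2-(tert-butyldimethylsilyloxy)-6-{[1-(4-tert-butyldimethylsilyloxy-3-methoxyphenyl)vinyl]oxy}-4-methoxy-3,5-bis(3-methylbut-2-enyl)benzaldehyde, via vinyl ether acetal 12 (not isolated)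
Conditions: Cp2TiMe2 (3 equiv), toluene–THF, 65 °C, dark; hexane, filtration through basic alumina; then PPTS (5 mol %), THF–H2O (2:1), 0 °C, short contact; NaHCO3 quench
Reagents that add atoms: dimethyltitanocene, C[Ti](C)(C1C=CC=C1)C1C=CC=C1; water, O
Why: Heated dimethyltitanocene gives titanocene methylidene, which turns the aryl ester C=O into C=CH2 by [2+2] addition and cycloreversion (Petasis methylenation, the standard route from aryl benzoates to 1-aryloxy-1-arylethenes) without touching acetal, silyl ethers or trisubstituted alkenes, and the trioxygenated benzaldehyde acetal then ionises in water-rich, weakly acidic medium far faster than the aryl enol ether is C-protonated, so the aldehyde should be released with the vinyl ether and both TBS ethers intact.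

Step 7
Reactants: 13 2-(tert-butyldimethylsilyloxy)-6-{[1-(4-tert-butyldimethylsilyloxy-3-methoxyphenyl)vinyl]oxy}-4-methoxy-3,5-bis(3-methylbut-2-enyl)benzaldehyde
Product: 14 (2S)-5-(tert-butyldimethylsilyloxy)-2-[4-(tert-butyldimethylsilyloxy)-3-methoxyphenyl]-7-methoxy-6,8-bis(3-methylbut-2-enyl)chroman-4-one
Conditions: [Rh(cod)Cl]2 (2.5 mol %), DTBM-SEGPHOS (5.5 mol %, the enantiomer that gives (2S)-14), NaBArF4 (5 mol %), 2,6-di-tert-butyl-4-methylpyridine (10 mol %), 1,4-dioxane, 60 °C
Reagents that add atoms: none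
Why: Proposed new method: cationic Rh(I) binds O1 and the enol-ether alkene, inserts into the formyl C–H bond and transfers the hydride to the aryl-bearing alkene carbon (future C2) so that rhodium ends on the terminal CH2, and C–C reductive elimination from the seven-membered acyl–alkyl rhodacycle forms C3–C4. The closest known reaction type is rhodium-catalysed enantioselective intramolecular alkene hydroacylation of 1,1-disubstituted ortho-vinylbenzaldehydes (to 3-substituted indanones) and of ortho-allylbenzaldehydes (to six-membered benzo-fused ketones); an O-bound 1-arylvinyl ether has not been used. Ring C closes in a formal 6-endo-trig mode, the acyl carbon bonding to the terminal alkene carbon. C2 is set in the hydride-transfer (migratory insertion) step by the chiral bisphosphine on rhodium, that is by catalyst control, since the substrate has no other stereocentre. The step needs endo regiochemistry, hydroacylation ahead of decarbonylation, and one alkene face; the 1,1-disubstitution disfavours the tertiary α-oxybenzyl rhodium required for 5-exo closure (which would give a 2-methyl-2-arylbenzofuran-3-one), O1 and alkene coordination keep the acyl hydride saturated, and the silyl cap on O5 keeps that oxygen off the metal.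

Step 8
Reactants: 14 (2S)-5-(tert-butyldimethylsilyloxy)-2-[4-(tert-butyldimethylsilyloxy)-3-methoxyphenyl]-7-methoxy-6,8-bis(3-methylbut-2-enyl)chroman-4-one
Product: 15 (2S)-5-hydroxy-2-(4-hydroxy-3-methoxyphenyl)-7-methoxy-6,8-bis(3-methylbut-2-enyl)chroman-4-one
Conditions: TBAF (2.5 equiv), AcOH (2.5 equiv), THF, 0 °C
Reagents that add atoms: none
Why: Fluoride cleaves both aryl Si–O bonds (desilylation), and the acetic acid buffer keeps the phenols protonated so that base-induced ring opening to the chalcone, which would racemise C2, is avoided, while the prenyl groups and the ketone are inert.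

Compound list
1 | 2,4,6-trihydroxybenzaldehyde | O=Cc1c(O)cc(O)cc1O | starting material
2 | prenyl bromide (1-bromo-3-methylbut-2-ene) | CC(C)=CCBr | starting material
3 | 2,4,6-trihydroxy-3,5-bis(3-methylbut-2-enyl)benzaldehyde | O=Cc1c(O)c(CC=C(C)C)c(O)c(CC=C(C)C)c1O | intermediate
4 | 2,6-dihydroxy-4-methoxy-3,5-bis(3-methylbut-2-enyl)benzaldehyde | O=Cc1c(O)c(CC=C(C)C)c(OC)c(CC=C(C)C)c1O | intermediate
5 | vanillic acid (4-hydroxy-3-methoxybenzoic acid) | COc1cc(C(=O)O)ccc1O | starting material
6 | tert-butyldimethylsilyl 4-(tert-butyldimethylsilyloxy)-3-methoxybenzoate | COc1cc(C(=O)O[Si](C)(C)C(C)(C)C)ccc1O[Si](C)(C)C(C)(C)C | intermediate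
7 | 4-(tert-butyldimethylsilyloxy)-3-methoxybenzoic acid | COc1cc(C(=O)O)ccc1O[Si](C)(C)C(C)(C)C | intermediate
8 | 4-(tert-butyldimethylsilyloxy)-3-methoxybenzoyl chloride | COc1cc(C(=O)Cl)ccc1O[Si](C)(C)C(C)(C)C | intermediate
9 | 2-formyl-3-hydroxy-5-methoxy-4,6-bis(3-methylbut-2-enyl)phenyl 4-(tert-butyldimethylsilyloxy)-3-methoxybenzoate | O=Cc1c(O)c(CC=C(C)C)c(OC)c(CC=C(C)C)c1OC(=O)c1ccc(O[Si](C)(C)C(C)(C)C)c(OC)c1 | intermediate
10 | 3-(tert-butyldimethylsilyloxy)-2-formyl-5-methoxy-4,6-bis(3-methylbut-2-enyl)phenyl 4-(tert-butyldimethylsilyloxy)-3-methoxybenzoate | O=Cc1c(O[Si](C)(C)C(C)(C)C)c(CC=C(C)C)c(OC)c(CC=C(C)C)c1OC(=O)c1ccc(O[Si](C)(C)C(C)(C)C)c(OC)c1 | intermediate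
11 | 3-(tert-butyldimethylsilyloxy)-2-(dimethoxymethyl)-5-methoxy-4,6-bis(3-methylbut-2-enyl)phenyl 4-(tert-butyldimethylsilyloxy)-3-methoxybenzoate | COC(OC)c1c(O[Si](C)(C)C(C)(C)C)c(CC=C(C)C)c(OC)c(CC=C(C)C)c1OC(=O)c1ccc(O[Si](C)(C)C(C)(C)C)c(OC)c1 | intermediate
12 | dimethyl acetal of 13: 1-(tert-butyldimethylsilyloxy)-3-{[1-(4-tert-butyldimethylsilyloxy-3-methoxyphenyl)vinyl]oxy}-2-(dimethoxymethyl)-5-methoxy-4,6-bis(3-methylbut-2-enyl)benzene | COC(OC)c1c(O[Si](C)(C)C(C)(C)C)c(CC=C(C)C)c(OC)c(CC=C(C)C)c1OC(=C)c1ccc(O[Si](C)(C)C(C)(C)C)c(OC)c1 | intermediate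
13 | 2-(tert-butyldimethylsilyloxy)-6-{[1-(4-tert-butyldimethylsilyloxy-3-methoxyphenyl)vinyl]oxy}-4-methoxy-3,5-bis(3-methylbut-2-enyl)benzaldehyde | O=Cc1c(O[Si](C)(C)C(C)(C)C)c(CC=C(C)C)c(OC)c(CC=C(C)C)c1OC(=C)c1ccc(O[Si](C)(C)C(C)(C)C)c(OC)c1 | intermediate
14 | (2S)-5-(tert-butyldimethylsilyloxy)-2-[4-(tert-butyldimethylsilyloxy)-3-methoxyphenyl]-7-methoxy-6,8-bis(3-methylbut-2-enyl)chroman-4-one | COc1cc([C@@H]2CC(=O)c3c(O[Si](C)(C)C(C)(C)C)c(CC=C(C)C)c(OC)c(CC=C(C)C)c3O2)ccc1O[Si](C)(C)C(C)(C)C | intermediate
15 | (2S)-5-hydroxy-2-(4-hydroxy-3-methoxyphenyl)-7-methoxy-6,8-bis(3-methylbut-2-enyl)chroman-4-one | COc1cc([C@@H]2CC(=O)c3c(O)c(CC=C(C)C)c(OC)c(CC=C(C)C)c3O2)ccc1O | target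

Total step count: 8. Longest linear sequence: 7 steps (steps 1, 2, 4, 5, 6, 7, 8 from compound 1).

Steps most likely to fail

Step 7. Decarbonylation of the acyl–rhodium hydride may outrun alkene insertion, closure may go 5-exo, facial selectivity in the hydride transfer may be poor, or adventitious acid may condense the enol ether with the aldehyde. The fallback makes the C2–aryl bond by a known asymmetric conjugate addition to a chromone; it sets out from prenyl bromide 2 and returns at target 15. Commercial 2,4,6-trihydroxyacetophenone is C-diprenylated with 2 (aq. KOH) to 1-[2,4,6-trihydroxy-3,5-bis(3-methylbut-2-enyl)phenyl]ethanone F1. Selective 4-O-methylation (Me2SO4, K2CO3, acetone) gives 1-[2,6-dihydroxy-4-methoxy-3,5-bis(3-methylbut-2-enyl)phenyl]ethanone F2. Condensation with N,N-dimethylformamide dimethyl acetal (toluene, 80 °C) gives the enaminone (E)-1-[2,6-dihydroxy-4-methoxy-3,5-bis(3-methylbut-2-enyl)phenyl]-3-(dimethylamino)prop-2-en-1-one F3. This is cyclised with acetic acid to 5-hydroxy-7-methoxy-6,8-bis(3-methylbut-2-enyl)chromen-4-one F4. Commercial 4-bromo-2-methoxyphenol is silylated (TBSCl, imidazole) to (4-bromo-2-methoxyphenoxy)(tert-butyl)dimethylsilane F5, and bromine–lithium exchange (n-BuLi, −78 °C), triisopropyl borate and aqueous work-up give [4-(tert-butyldimethylsilyloxy)-3-methoxyphenyl]boronic acid F6. Palladium(II)/pyridine-oxazoline-catalysed conjugate addition of F6 to F4 (Pd(OCOCF3)2, t-BuPyOx of the hand that gives 2S, NH4PF6, H2O, ClCH2CH2Cl, 60 °C) should give (2S)-2-[4-(tert-butyldimethylsilyloxy)-3-methoxyphenyl]-5-hydroxy-7-methoxy-6,8-bis(3-methylbut-2-enyl)chroman-4-one F7. Buffered fluoride as in step 8 then gives 15.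

Step 6. The hindered, electron-rich ester carbonyl may resist methylenation, or during acetal release the benzylic oxocarbenium may be captured by the neighbouring enol ether (Prins-type closure toward a flavylium) or the enol ether may hydrolyse. A failure of the masking in step 5 is answered by the same fallback. It builds the vinyl ether by etherification and elimination, with no titanium reagent and no aldehyde mask; it sets out from 4 and returns at 13. Commercial 2-methoxy-4-vinylphenol is silylated (TBSCl, imidazole) to tert-butyl(2-methoxy-4-vinylphenoxy)dimethylsilane F8. NBS in aqueous acetone at 0 °C gives the bromohydrin 2-bromo-1-[4-(tert-butyldimethylsilyloxy)-3-methoxyphenyl]ethanol F9. Mitsunobu etherification of one of the two equivalent phenols of 4 (PPh3, DIAD, THF, 0 °C) gives 2-{2-bromo-1-[4-(tert-butyldimethylsilyloxy)-3-methoxyphenyl]ethoxy}-6-hydroxy-4-methoxy-3,5-bis(3-methylbut-2-enyl)benzaldehyde F10. Dehydrobromination (DBU, dry MeCN, 70 °C) removes the benzylic hydrogen and bromide to give 2-{[1-(4-tert-butyldimethylsilyloxy-3-methoxyphenyl)vinyl]oxy}-6-hydroxy-4-methoxy-3,5-bis(3-methylbut-2-enyl)benzaldehyde F11. Silylation of the remaining phenol under non-acidic conditions (TBSCl, imidazole, DMF) then gives 13.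

Step 1. O-alkylation, mono-alkylation and dearomatising gem-dialkylation may compete with the double C-alkylation and leave a mixture. The fallback introduces the prenyl groups by electrophilic aromatic substitution on the neutral phenol instead of phenolate alkylation: 1 is treated with 2-methylbut-3-en-2-ol and BF3·OEt2 in dioxane at rt (Friedel–Crafts alkylation by the dimethylallyl cation, kept short to avoid chroman formation). It sets out from 1 and returns at 3 and makes no new compound.

Further compounds
F1 | step 7 | 1-[2,4,6-trihydroxy-3,5-bis(3-methylbut-2-enyl)phenyl]ethanone | CC(=O)c1c(O)c(CC=C(C)C)c(O)c(CC=C(C)C)c1O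
F2 | step 7 | 1-[2,6-dihydroxy-4-methoxy-3,5-bis(3-methylbut-2-enyl)phenyl]ethanone | CC(=O)c1c(O)c(CC=C(C)C)c(OC)c(CC=C(C)C)c1O
F3 | step 7 | (E)-1-[2,6-dihydroxy-4-methoxy-3,5-bis(3-methylbut-2-enyl)phenyl]-3-(dimethylamino)prop-2-en-1-one | CN(C)/C=C/C(=O)c1c(O)c(CC=C(C)C)c(OC)c(CC=C(C)C)c1O
F4 | step 7 | 5-hydroxy-7-methoxy-6,8-bis(3-methylbut-2-enyl)chromen-4-one | O=c1ccoc2c(CC=C(C)C)c(OC)c(CC=C(C)C)c(O)c12
F5 | step 7 | (4-bromo-2-methoxyphenoxy)(tert-butyl)dimethylsilane | COc1cc(Br)ccc1O[Si](C)(C)C(C)(C)C
F6 | step 7 | [4-(tert-butyldimethylsilyloxy)-3-methoxyphenyl]boronic acid | COc1cc(B(O)O)ccc1O[Si](C)(C)C(C)(C)C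
F7 | step 7 | (2S)-2-[4-(tert-butyldimethylsilyloxy)-3-methoxyphenyl]-5-hydroxy-7-methoxy-6,8-bis(3-methylbut-2-enyl)chroman-4-one | COc1cc([C@@H]2CC(=O)c3c(O)c(CC=C(C)C)c(OC)c(CC=C(C)C)c3O2)ccc1O[Si](C)(C)C(C)(C)C
F8 | step 6 | tert-butyl(2-methoxy-4-vinylphenoxy)dimethylsilane | C=Cc1ccc(O[Si](C)(C)C(C)(C)C)c(OC)c1
F9 | step 6 | 2-bromo-1-[4-(tert-butyldimethylsilyloxy)-3-methoxyphenyl]ethanol (racemic) | OC(CBr)c1ccc(O[Si](C)(C)C(C)(C)C)c(OC)c1
F10 | step 6 | 2-{2-bromo-1-[4-(tert-butyldimethylsilyloxy)-3-methoxyphenyl]ethoxy}-6-hydroxy-4-methoxy-3,5-bis(3-methylbut-2-enyl)benzaldehyde (racemic) | O=Cc1c(O)c(CC=C(C)C)c(OC)c(CC=C(C)C)c1OC(CBr)c1ccc(O[Si](C)(C)C(C)(C)C)c(OC)c1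
F11 | step 6 | 2-{[1-(4-tert-butyldimethylsilyloxy-3-methoxyphenyl)vinyl]oxy}-6-hydroxy-4-methoxy-3,5-bis(3-methylbut-2-enyl)benzaldehyde | O=Cc1c(O)c(CC=C(C)C)c(OC)c(CC=C(C)C)c1OC(=C)c1ccc(O[Si](C)(C)C(C)(C)C)c(OC)c1
F0 | step 1 | none | none
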